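**Strategy.** Ring B is built last. Disconnecting C1'–C2' and C5'–C6' turns the 2',4'-dihydroxyphenyl group into an ethynyl group on C2 of a finished chromone (giving C1' and C6') and an acetoacetate-derived 1,1,3-trioxygenated diene (giving C2'–C5' with both oxygens). One Diels–Alder/aromatisation operation should therefore forge the whole resorcinol ring. The feature exploited is the 1,3-placement of the C2' and C4' hydroxyls beside C1', together with the C2=C3–C4=O unit of ring C, which polarises the alkyne. The precursor is 2-ethynyl-5,6,7,8-tetramethoxychromone; O5 travels as a methyl ether, which the peri C4 carbonyl later allows to be cleaved selectively.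

Key step: step 8

Remark: O5 is carried as its methyl ether, which serves as the protecting group, so ring A needs no separate protection or deprotection steps. The geometry of enol ether 12 and of the ketene acetal in 13 is immaterial, because these carbons end up in aromatic ring B.

**Step 1**
Reactants: 1 1,2,3-trimethoxybenzene
Product: 2 1,5-dibromo-2,3,4-trimethoxybenzene
Conditions: Br2 (2.1 equiv), CH2Cl2, 0 °C → rt
Reagents that add atoms: bromine, BrBr
Why: Electrophilic aromatic bromination; C4 and C6 of 1 are each ortho and para to an outer methoxy group, whereas C5 is activated only by the twisted central methoxy group, so two equivalents should stop at the 4,6-dibromide.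

**Step 2**
Reactants: 2 1,5-dibromo-2,3,4-trimethoxybenzene
Product: 3 pentamethoxybenzene
Conditions: NaOMe (25% in MeOH, excess), CuBr (0.2 equiv), DMF, 110 °C
Reagents that add atoms: sodium methoxide, C[O-].[Na+]
Why: Copper-catalysed Ullmann-type methoxylation of aryl bromides with NaOMe is a standard entry to polymethoxybenzenes from electron-rich bromoanisoles, and the two C–Br bonds of 2 are equivalent.

**Step 3**
Reactants: 3 pentamethoxybenzene
Product: 5 1-(2-hydroxy-3,4,5,6-tetramethoxyphenyl)ethan-1-one, via pentamethoxyacetophenone 4 (not isolated)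
Conditions: AcCl, AlCl3, Et2O, 0 °C → rt; then aq. HCl
Reagents that add atoms: acetyl chloride, CC(=O)Cl
Why: Friedel–Crafts acylation can occur only at the single free position of 3, and AlCl3 bound to the new carbonyl should then cleave one of the two equivalent ortho methyl ethers through a six-membered chelate, the aluminium phenoxide formed shielding the second ortho methoxy group.

**Step 4**
Reactants: 5 1-(2-hydroxy-3,4,5,6-tetramethoxyphenyl)ethan-1-one; 6 ethyl 2,2-diethoxyacetate
Product: 9 5,6,7,8-tetramethoxy-4-oxo-4H-chromene-2-carbaldehyde, via diethoxy diketone 7 (not isolated), via chromone diethyl acetal 8 (not isolated)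
Conditions: NaH (4 equiv), THF, 0 °C → reflux; then AcOH, 2 M aq. HCl, 60 °C
Reagents that add atoms: water, O
Why: A crossed Claisen condensation of the dianion of 5 with ester 6 (which does not self-condense) should give the 1,3-diketone, which in aqueous acid undergoes the usual cyclodehydration of an o-hydroxyaryl 1,3-diketone to the chromone and loses its acetal by hydrolysis in the same pot.

**Step 5**
Reactants: 9 5,6,7,8-tetramethoxy-4-oxo-4H-chromene-2-carbaldehyde
Product: 10 2-ethynyl-5,6,7,8-tetramethoxy-4H-chromen-4-one
Conditions: TMSCHN2, n-BuLi, THF, −78 °C; this solution added to 9 in THF, −78 → 0 °C; AcOH quench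
Reagents that add atoms: trimethylsilyldiazomethane, C[Si](C)(C)C=[N+]=[N-]
Why: Colvin rearrangement: addition of the lithiated diazo reagent to the non-enolisable aldehyde, Peterson-type loss of silanolate and loss of N2 give an alkylidene carbene whose 1,2-hydrogen shift delivers the terminal alkyne, and the aprotic, low-temperature conditions avoid alkoxide that could add to the formylchromone or to the ynenone product.

**Step 6**
Reactants: 11 methyl acetoacetate
Product: 12 methyl 3-(trimethylsilyloxy)but-2-enoate (E/Z mixture)
Conditions: TMSCl, Et3N, hexane, rt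
Reagents that add atoms: chlorotrimethylsilane, C[Si](C)(C)Cl
Why: O-Silylation of the β-keto ester enol (silyl enol ether formation) is the standard first stage towards 1,3-bis(silyloxy)dienes, and the double-bond geometry is lost in the next step.

**Step 7**
Reactants: 12 methyl 3-(trimethylsilyloxy)but-2-enoate
Product: 13 1-methoxy-1,3-bis(trimethylsilyloxy)buta-1,3-diene
Conditions: LiN(iPr)2, THF, −78 °C; TMSCl, −78 °C → rt; distilled and used fresh
Reagents that add atoms: chlorotrimethylsilane, C[Si](C)(C)Cl
Why: Kinetic deprotonation of the γ-methyl group gives the vinylogous ester dienolate, whose O-silylation (silyl ketene acetal formation) should give the diene.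

**Step 8**
Reactants: 10 2-ethynyl-5,6,7,8-tetramethoxy-4H-chromen-4-one; 13 1-methoxy-1,3-bis(trimethylsilyloxy)buta-1,3-diene
Product: 15 2-(2,4-dihydroxyphenyl)-5,6,7,8-tetramethoxy-4H-chromen-4-one, via cyclohexadiene cycloadduct 14 (not isolated)
Conditions: 13 (3 equiv, in portions), toluene, 80 °C, sealed tube, N2; then 1 M HCl, THF, rt
Reagents that add atoms: none
Why: Proposed new method: a 2-ethynylchromone has not served as the 2π partner of a 1,1,3-trioxygenated diene, but its alkyne is a vinylogous ynone (HC≡C–C2=C3–C4=O) with the largest LUMO coefficient on the terminal carbon, so the nucleophilic CH2 terminus of 13 should bond there (C5'–C6') and the ketene acetal carbon to the internal carbon (C1'–C2') in a normal-demand, asynchronous [4+2] cycloaddition; the closest known reaction type is the Diels–Alder benzannulation of such silyl ketene acetal dienes with acetylenic ketones and esters to give resorcinols. Ring B closes by this intermolecular [4+2] mode with both ring bonds made in the one cycloaddition, and a stepwise variant (vinylogous Mukaiyama–Michael addition, then closure of the allenyl enolate onto the ketene acetal carbon) would converge on the same adduct 14. Aqueous acid should then collapse the mixed methyl silyl ketal at C2' to a carbonyl and cleave the C4' silyl enol ether, after which the cyclohexenedione tautomerises irreversibly to the resorcinol. No stereocentre survives, since the racemic ketal carbon of 14 becomes the sp2 carbon C2'. The step needs regioselectivity (the C2' oxygen next to C1') and chemoselectivity for the alkyne over the C2=C3 bond; the first should be secured by the matched polarisation of ynenone and diene, the second by the C2=C3 bond being trisubstituted and donor-substituted by O1 while the terminal alkyne is unhindered.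

**Step 9**
Reactants: 15 2-(2,4-dihydroxyphenyl)-5,6,7,8-tetramethoxy-4H-chromen-4-one
Product: 16 tamadone, 2-(2,4-dihydroxyphenyl)-5-hydroxy-6,7,8-trimethoxy-4H-chromen-4-one
Conditions: BCl3 (5 equiv), CH2Cl2, −78 → 0 °C; then MeOH, H2O
Reagents that add atoms: none
Why: Chelation-directed Lewis acid ether cleavage: BCl3 bridges the C4 carbonyl and the peri O5 so that chloride removes only that methyl group, as is routine for 5-methoxyflavones, while the C6, C7 and C8 methyl ethers lack this assistance at or below 0 °C.

**Compound list**
1 | 1,2,3-trimethoxybenzene | COc1cccc(OC)c1OC | starting material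
2 | 1,5-dibromo-2,3,4-trimethoxybenzene | COc1c(Br)cc(Br)c(OC)c1OC | intermediate
3 | pentamethoxybenzene | COc1cc(OC)c(OC)c(OC)c1OC | intermediate
4 | 1-(2,3,4,5,6-pentamethoxyphenyl)ethan-1-one | CC(=O)c1c(OC)c(OC)c(OC)c(OC)c1OC | intermediate (not isolated)
5 | 1-(2-hydroxy-3,4,5,6-tetramethoxyphenyl)ethan-1-one | CC(=O)c1c(O)c(OC)c(OC)c(OC)c1OC | intermediate
6 | ethyl 2,2-diethoxyacetate | CCOC(=O)C(OCC)OCC | starting material
7 | 4,4-diethoxy-1-(2-hydroxy-3,4,5,6-tetramethoxyphenyl)butane-1,3-dione | CCOC(OCC)C(=O)CC(=O)c1c(O)c(OC)c(OC)c(OC)c1OC | intermediate (not isolated)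
8 | 2-(diethoxymethyl)-5,6,7,8-tetramethoxy-4H-chromen-4-one | CCOC(OCC)c1cc(=O)c2c(OC)c(OC)c(OC)c(OC)c2o1 | intermediate (not isolated)
9 | 5,6,7,8-tetramethoxy-4-oxo-4H-chromene-2-carbaldehyde | COc1c(OC)c(OC)c2c(=O)cc(C=O)oc2c1OC | intermediate
10 | 2-ethynyl-5,6,7,8-tetramethoxy-4H-chromen-4-one | COc1c(OC)c(OC)c2c(=O)cc(C#C)oc2c1OC | intermediate
11 | methyl acetoacetate | COC(=O)CC(C)=O | starting material
12 | methyl 3-(trimethylsilyloxy)but-2-enoate (E/Z mixture, geometry not defined) | COC(=O)C=C(C)O[Si](C)(C)C | intermediate
13 | (1Z)-1-methoxy-1,3-bis(trimethylsilyloxy)buta-1,3-diene (geometry immaterial) | CO/C(O[Si](C)(C)C)=C/C(=C)O[Si](C)(C)C | intermediate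
14 | 2-[6-methoxy-4,6-bis(trimethylsilyloxy)cyclohexa-1,4-dien-1-yl]-5,6,7,8-tetramethoxy-4H-chromen-4-one (racemic at the ketal carbon) | COc1c(OC)c(OC)c2c(=O)cc(C3=CCC(O[Si](C)(C)C)=CC3(OC)O[Si](C)(C)C)oc2c1OC | intermediate (not isolated)
15 | 2-(2,4-dihydroxyphenyl)-5,6,7,8-tetramethoxy-4H-chromen-4-one | COc1c(OC)c(OC)c2c(=O)cc(-c3ccc(O)cc3O)oc2c1OC | intermediate
16 | tamadone, 2-(2,4-dihydroxyphenyl)-5-hydroxy-6,7,8-trimethoxy-4H-chromen-4-one | COc1c(OC)c(O)c2c(=O)cc(-c3ccc(O)cc3O)oc2c1OC | target

**Step count.** Total: 9 steps. Longest linear sequence: 7 steps (steps 1–5, 8 and 9); steps 6 and 7 form the two-step diene branch.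

**Steps most likely to fail**

Step 8. The diene may isomerise by silyl migration or decompose on heating faster than it adds to an alkyne that is only vinylogously activated, or it may add in Michael fashion and oligomerise. The fallback brings ring B in preformed by known flavone chemistry and sets out from acetophenone 5. Claisen–Schmidt condensation of 5 with commercial 2,4-bis(benzyloxy)benzaldehyde (KOH, EtOH, rt) should give the chalcone (E)-3-[2,4-bis(benzyloxy)phenyl]-1-(2-hydroxy-3,4,5,6-tetramethoxyphenyl)prop-2-en-1-one F1. Oxidative cyclisation (catalytic I2, DMSO, 120 °C) should give 2-[2,4-bis(benzyloxy)phenyl]-5,6,7,8-tetramethoxy-4H-chromen-4-one F2. Hydrogenolysis (H2, 10% Pd/C, EtOAc/MeOH, rt) comes back to the route at 15, ahead of step 9.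

Step 5. The lithiated diazo reagent may attack C2 of the chromone instead of the aldehyde, or undergo dipolar cycloaddition to the electron-poor alkyne once it forms. The fallback replaces the diazo homologation by olefination and elimination and sets out from aldehyde 9. Stork–Zhao olefination ((iodomethyl)triphenylphosphonium iodide, NaN(SiMe3)2, THF, −78 °C) should give (Z)-2-(2-iodoethenyl)-5,6,7,8-tetramethoxy-4H-chromen-4-one F3. Anti-dehydroiodination (DBU, THF, rt to 50 °C) comes back at alkyne 10.

Step 3. Under AlCl3 the demethylation may run past the mono-phenol stage, or the central methoxy groups of the very electron-rich ring may be cleaved before acylation is complete. The fallback separates C–C bond formation from ether cleavage and sets out from 3. Lithiation at the only ring C–H, flanked by two methoxy groups (n-BuLi, THF, 0 °C), and acylation with N-methoxy-N-methylacetamide should give ketone 4, now isolated. One equivalent of BCl3 (CH2Cl2, −78 → 0 °C) should then remove a single ortho methyl group and come back at 5 (no new compound, F0).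

**Further compounds**
F1 | step 8 | (E)-3-[2,4-bis(benzyloxy)phenyl]-1-(2-hydroxy-3,4,5,6-tetramethoxyphenyl)prop-2-en-1-one | COc1c(OC)c(OC)c(C(=O)/C=C/c2ccc(OCc3ccccc3)cc2OCc2ccccc2)c(O)c1OC
F2 | step 8 | 2-[2,4-bis(benzyloxy)phenyl]-5,6,7,8-tetramethoxy-4H-chromen-4-one | COc1c(OC)c(OC)c2c(=O)cc(-c3ccc(OCc4ccccc4)cc3OCc3ccccc3)oc2c1OC
F3 | step 5 | (Z)-2-(2-iodoethenyl)-5,6,7,8-tetramethoxy-4H-chromen-4-one | COc1c(OC)c(OC)c2c(=O)cc(/C=C\I)oc2c1OC
F0 | step 3 | none | none
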